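All constants are those of an exercise; what happens was integrated by code.

The constants below pit a single-handed catalyst, which couples the left-handed substrate faster than the right-handed one, against a racemisation of the product that wears its preference away.

    solid reagent ⇌ coupling partner, rate k1*(cs1 - [coupling partner]) while solid is left; crystals form when [coupling partner] > cs1 (cs1 = 0.065 M, k1 = 0.086 min⁻¹)
    coupling partner + free catalyst + right-handed substrate → free catalyst + right-handed product (k2 = 150 M⁻² min⁻¹)
    coupling partner + free catalyst + left-handed substrate → free catalyst + left-handed product (k3 = 1400 M⁻² min⁻¹)
    left-handed product ⇌ right-handed product (k4 = 0.60 min⁻¹)
    2 free catalyst → spent catalyst (k5 = 650 M⁻¹ min⁻¹)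

the same everywhere: left-handed substrate 0.12 M; solid reagent 0.180 M; right-handed substrate 0.12 M; time 6.0 min

| charge | free catalyst |
|---|---|
| cedar | 0.30 mM |
| ash | 0.50 mM |
| maple | 0.60 mM |
| birch | 1.0 mM |

- free catalyst is single-handed; left-handed substrate and right-handed substrate are mirror images of each other, charged as a racemate, each of them at the stated concentration
- where a step has two of a species, its rate is k times that concentration squared, and two are used at each turn
- solid reagent is a solid; its amount is given per volume of the solution
- at the start none of the solid reagent is in solution
- an excess is the difference of the two amounts in percent of their sum
- "hardly changes" means that all values lie within two and a half points (for a concentration: within two and a half percent of the largest)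
- run time (cedar): 6.0 min

* excess of left-handed product over right-handed product at the end for cedar, ash, maple, birch, in this order
* the shape of the row from first to last (rises all the way / falls all the way / hardly changes / rises, then falls / falls, then rises)

At the bench you would read the excess straight off the two rate constants. Freeze the substrates at their equal charges, and left-handed product forms with 1400 M⁻² min⁻¹ against 150 M⁻² min⁻¹ for right-handed product. The selectivity E, the difference of these constants over their sum, is then 80.6%. That rule of thumb describes fresh product. Racemisation erases the difference between the two products with rate constant 1.20 min⁻¹, so define the memory time τ as its inverse, 0.833 min. Your run lasts 7.20 memory times, which puts it past the border of the rule.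

So I reckon differently. The difference of the products holds near E times the end rate times τ, while their total is the mean rate times the run time t. The excess is therefore the flat-rate excess X, which is Eτ/t, multiplied by the end rate over the mean rate. Here X is 11.2%, and no catalyst charge enters it, so I commit to about that value in each flask and to a row that hardly changes.

My hand stops at the rate ratio. The coupling partner climbs on a time of 11.6 min, longer than the run, while the free catalyst has a first half-life, by its own second-order loss step alone, of 2.56 min in cedar and 0.769 min in birch. The rate is thus not flat, and I can give no firm factor.

The forecast stands above my figure and slopes down: 14.1%, 13.2%, 12.9%, 12.2%, so hardly changes. Its ground is that “the difference only remembers the last minute or so”.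

The simulation gives 14.1%, 13.2%, 12.9%, 12.2%, so hardly changes, as the forecast said. At the end cedar keeps 29.9% of its free catalyst and birch keeps 11.4%. Held against the flat-rate excess of 11.2%, the cedar reading is larger by a factor of 1.26, which the rule reads as its end rate over its mean rate, and the same reading for birch gives 1.09.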